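**Retrosynthetic overview**
- The four phenols are unmasked last, from their methoxymethyl (MOM) ethers, under mild acid.
- The protected target is cut into four pieces that are joined in one flask. These are a ring A benzylstannane carrying C4, an (R)-aryl epoxide (O1–C2–C3 with ring B), 1,4-dimethylpiperazine-2,3-dione (both C=O) and a ring D aryl bromide. The bonds made are C3–C4, O1–C8a, C8–C(=O) and C(=O)–ring D.
- Enabling feature: on ring A the atoms C4a (bearing C4H2), C8a (bearing O1), C8 (bearing the acyl carbon) and C7 (bearing O) stand in a row. O1 and the acyl group are therefore the two ortho partners taken up by a C8≡C8a aryne. That aryne is polarised by the C7 oxygen and can be reached only at C8a by the C4–C3–C2–O tether. O1–C2–C3 is an opened aryl epoxide, so C2 enters as a ready-made stereocentre.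
- The stannane comes from 5-fluororesorcinol, the epoxide from 2-chloro-4'-hydroxyacetophenone by asymmetric transfer hydrogenation, and the bromide from 4-bromophenol.
- Ring order: rings A, B and D are bought as benzene rings. Ring C (the dihydropyran) is the only ring formed, in the key step.

Key step: step 8

Remark: flavan numbering is used (O1, C2, C3, C4, C4a, C5 to C8, C8a). The target is taken as the open 1,2-diketone tautomer that is drawn, and its reversible hemiketal with the C7 hydroxyl is treated as the same compound.

**Step 1**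
Reactants: 1 5-fluorobenzene-1,3-diol
Product: 2 2-fluoro-4,6-dihydroxybenzaldehyde
Conditions: POCl3, DMF, MeCN, 0 °C → rt; then H2O, 50 °C
Reagents that add atoms: N,N-dimethylformamide CN(C)C=O; water O
Why: Vilsmeier–Haack formylation, in which the chloroiminium ion should attack the position para to one hydroxyl and ortho to the other (beside fluorine), as 5-substituted resorcinols do, and not the crowded site between the two hydroxyls.

**Step 2**
Reactants: 2 2-fluoro-4,6-dihydroxybenzaldehyde
Product: 3 2-fluoro-4,6-bis(methoxymethoxy)benzaldehyde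
Conditions: NaH, MOMCl, DMF, 0 °C → rt
Reagents that add atoms: chloromethyl methyl ether COCCl
Why: Williamson-type O-alkylation of both phenoxides (full deprotonation by NaH also frees the hydrogen-bonded one) gives acetals that are inert to organolithiums.

**Step 3**
Reactants: 3 2-fluoro-4,6-bis(methoxymethoxy)benzaldehyde
Product: 4 [2-fluoro-4,6-bis(methoxymethoxy)phenyl]methanol
Conditions: NaBH4, MeOH, 0 °C
Reagents that add atoms: none
Why: Borohydride 1,2-reduction of the aldehyde leaves the aryl fluoride and the MOM acetals untouched.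

**Step 4**
Reactants: 4 [2-fluoro-4,6-bis(methoxymethoxy)phenyl]methanol
Product: 6 tributyl{[2-fluoro-4,6-bis(methoxymethoxy)phenyl]methyl}stannane, via benzylic mesylate 5 (not isolated)
Conditions: n-BuLi, THF, −78 °C; MsCl, −78 → −40 °C; then Bu3SnLi (from Bu3SnH, LiN(i-Pr)2, THF, 0 °C), −78 → 0 °C
Reagents that add atoms: tributylstannane CCCC[SnH](CCCC)CCCC
Why: One-flask sulfonate activation and SN2 displacement by a stannyl anion is the standard way from allylic and benzylic alcohols to their tributylstannanes, and the aprotic medium avoids acid that would cleave MOM.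

**Step 5**
Reactants: 7 2-chloro-1-(4-hydroxyphenyl)ethan-1-one
Product: 8 2-chloro-1-[4-(methoxymethoxy)phenyl]ethan-1-one
Conditions: MOMCl, i-Pr2NEt, CH2Cl2, 0 °C → rt
Reagents that add atoms: chloromethyl methyl ether COCCl
Why: O-alkylation of the acidic para-acylphenol with a hindered amine base spares the α-chloroketone.

**Step 6**
Reactants: 8 2-chloro-1-[4-(methoxymethoxy)phenyl]ethan-1-one
Product: 10 (2R)-2-[4-(methoxymethoxy)phenyl]oxirane, via (R)-chlorohydrin 9 (not isolated)
Conditions: RuCl[(S,S)-TsDPEN](p-cymene) cat., HCO2H/Et3N 5:2, EtOAc, rt; then 2 M aq NaOH, i-PrOH, 0 °C → rt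
Reagents that add atoms: none
Why: Asymmetric transfer hydrogenation of the α-chloro aryl ketone sets the carbinol centre in the six-membered hydride-transfer transition state of the (S,S)-catalyst (R chlorohydrin), and the intramolecular Williamson closure at CH2Cl does not touch this centre.

**Step 7**
Reactants: 11 4-bromophenol
Product: 12 1-bromo-4-(methoxymethoxy)benzene
Conditions: MOMCl, i-Pr2NEt, CH2Cl2, 0 °C → rt
Reagents that add atoms: chloromethyl methyl ether COCCl
Why: Routine phenol O-alkylation gives a bromide fit for bromine–lithium exchange.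

**Step 8**
Reactants: 6 tributyl{[2-fluoro-4,6-bis(methoxymethoxy)phenyl]methyl}stannane; 10 (2R)-2-[4-(methoxymethoxy)phenyl]oxirane; 12 1-bromo-4-(methoxymethoxy)benzene; 13 1,4-dimethylpiperazine-2,3-dione
Product: 22 1-{(2S)-5,7-bis(methoxymethoxy)-2-[4-(methoxymethoxy)phenyl]-3,4-dihydro-2H-chromen-8-yl}-2-[4-(methoxymethoxy)phenyl]ethane-1,2-dione, via benzyllithium 14 (not isolated), via lithium alkoxide 15 (not isolated), via ring-lithiated fluoroarene 16 (not isolated), via aryne 17 (not isolated), via 8-lithioflavan 18 (not isolated), via mono-adduct 19 (not isolated), via aryllithium 20 (not isolated), via bis-adduct 21 (not isolated)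
Conditions: n-BuLi, THF, −78 °C; then 10, −78 → −20 °C; n-BuLi, PMDTA, −78 → −10 °C; 13, −78 °C; then 20 (from 12, n-BuLi, THF, −78 °C, second flask), −78 → 0 °C; AcOH, H2O
Reagents that add atoms: none
Why: Proposed new method: tin–lithium exchange converts 6 into benzyllithium 14, whose carbanion C4 opens epoxide 10 by SN2 attack at the unsubstituted carbon C3 to give alkoxide 15, n-BuLi/PMDTA then removes the ring proton between F and OMOM (C8–H) to give 16, loss of LiF on warming gives the C8≡C8a aryne 17, the tethered alkoxide adds to C8a, and the aryllithium 18 left at C8 adds to one carbonyl of diamide 13 (19) before aryllithium 20 adds to the other (21), both tetrahedral adducts surviving until the acidic quench releases the 1,2-diketone. The closest known reaction types are epoxide opening by benzyllithiums made from benzylstannanes, the anionic benzyne cyclisation of tethered heteroatom nucleophiles with electrophilic capture of the new aryllithium, and the synthesis of unsymmetrical 1,2-diketones from 13 and two different organolithiums; only their coupling in one flask is new. Ring C, the only ring formed, closes in the 6-exo-dig mode, since O1 attacks the alkyne carbon C8a while C8 stays outside the new ring. No stereocentre is created: C2 is the substituted epoxide carbon of 10, its C–O bond is never broken, and the descriptor changes from R to S only because the CIP ranks of aryl and CH2 are exchanged. The side of addition to the aryne is fixed twice, by the C4–C3–C2 tether on C4a that can reach only C8a, and by the inductively withdrawing C7–OMOM group beside C8, which distorts the triple bond so that the nucleophile adds at the remote carbon C8a and the charge develops at C8 next to oxygen, where OMOM also chelates lithium. The step further needs terminal instead of benzylic opening of 10, favoured by the Lewis-acid-free carbanion conditions, and C8–H instead of C6–H lithiation, favoured because fluorine acidifies more strongly than OMOM, because PMDTA saturates lithium and so weakens guidance by the two OMOM groups around C6, and because the alkoxide-bound base aggregate sits on the fluorine side of ring A.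

**Step 9**
Reactants: 22 1-{(2S)-5,7-bis(methoxymethoxy)-2-[4-(methoxymethoxy)phenyl]-3,4-dihydro-2H-chromen-8-yl}-2-[4-(methoxymethoxy)phenyl]ethane-1,2-dione
Product: 23 1-[(2S)-5,7-dihydroxy-2-(4-hydroxyphenyl)-3,4-dihydro-2H-chromen-8-yl]-2-(4-hydroxyphenyl)ethane-1,2-dione
Conditions: 3 M aq HCl, THF/i-PrOH, 40 °C
Reagents that add atoms: none
Why: Acid-catalysed acetal hydrolysis of the four aryl MOM ethers through oxocarbenium ions should be much faster than ionisation of the C2–O1 benzylic ether, so the C2 configuration should be kept, and the alcohol-poor aqueous medium disfavours ketalisation of the diketone.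

**Compound list**
1 | 5-fluorobenzene-1,3-diol | Oc1cc(O)cc(F)c1 | starting material
2 | 2-fluoro-4,6-dihydroxybenzaldehyde | O=Cc1c(O)cc(O)cc1F | intermediate
3 | 2-fluoro-4,6-bis(methoxymethoxy)benzaldehyde | O=Cc1c(OCOC)cc(OCOC)cc1F | intermediate
4 | [2-fluoro-4,6-bis(methoxymethoxy)phenyl]methanol | OCc1c(OCOC)cc(OCOC)cc1F | intermediate
5 | [2-fluoro-4,6-bis(methoxymethoxy)phenyl]methyl methanesulfonate | CS(=O)(=O)OCc1c(OCOC)cc(OCOC)cc1F | intermediate
6 | tributyl{[2-fluoro-4,6-bis(methoxymethoxy)phenyl]methyl}stannane | CCCC[Sn](CCCC)(CCCC)Cc1c(OCOC)cc(OCOC)cc1F | intermediate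
7 | 2-chloro-1-(4-hydroxyphenyl)ethan-1-one | O=C(CCl)c1ccc(O)cc1 | starting material
8 | 2-chloro-1-[4-(methoxymethoxy)phenyl]ethan-1-one | O=C(CCl)c1ccc(OCOC)cc1 | intermediate
9 | (1R)-2-chloro-1-[4-(methoxymethoxy)phenyl]ethan-1-ol | O[C@@H](CCl)c1ccc(OCOC)cc1 | intermediate
10 | (2R)-2-[4-(methoxymethoxy)phenyl]oxirane | C1O[C@@H]1c1ccc(OCOC)cc1 | intermediate
11 | 4-bromophenol | Oc1ccc(Br)cc1 | starting material
12 | 1-bromo-4-(methoxymethoxy)benzene | COCOc1ccc(Br)cc1 | intermediate
13 | 1,4-dimethylpiperazine-2,3-dione | CN1CCN(C)C(=O)C1=O | starting material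
14 | [2-fluoro-4,6-bis(methoxymethoxy)benzyl]lithium | [Li]Cc1c(OCOC)cc(OCOC)cc1F | intermediate
15 | lithium (1S)-3-[2-fluoro-4,6-bis(methoxymethoxy)phenyl]-1-[4-(methoxymethoxy)phenyl]propan-1-olate | [Li]O[C@H](c1ccc(OCOC)cc1)CCc1c(OCOC)cc(OCOC)cc1F | intermediate
16 | alkoxide 15 lithiated at the ring carbon between F and OMOM | [Li]O[C@H](c1ccc(OCOC)cc1)CCc1c(OCOC)cc(OCOC)c([Li])c1F | intermediate
17 | aryne (C8≡C8a) carrying the lithium alkoxide tether | [Li]O[C@H](c1ccc(OCOC)cc1)CCC1=C(OCOC)C=C(OCOC)C#C1 | intermediate
18 | (2S)-8-lithio-5,7-bis(methoxymethoxy)-2-[4-(methoxymethoxy)phenyl]chromane | [Li]c1c(OCOC)cc(OCOC)c2c1O[C@H](c1ccc(OCOC)cc1)CC2 | intermediate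
19 | lithium hemiaminal from 18 and 13 (one carbonyl added) | CN1CCN(C)C(O[Li])(c2c(OCOC)cc(OCOC)c3c2O[C@H](c2ccc(OCOC)cc2)CC3)C1=O | intermediate
20 | [4-(methoxymethoxy)phenyl]lithium | [Li]c1ccc(OCOC)cc1 | intermediate
21 | dilithium bis-hemiaminal from 19 and 20 | CN1CCN(C)C(O[Li])(c2c(OCOC)cc(OCOC)c3c2O[C@H](c2ccc(OCOC)cc2)CC3)C1(O[Li])c1ccc(OCOC)cc1 | intermediate
22 | 1-{(2S)-5,7-bis(methoxymethoxy)-2-[4-(methoxymethoxy)phenyl]-3,4-dihydro-2H-chromen-8-yl}-2-[4-(methoxymethoxy)phenyl]ethane-1,2-dione | O=C(C(=O)c1c(OCOC)cc(OCOC)c2c1O[C@H](c1ccc(OCOC)cc1)CC2)c1ccc(OCOC)cc1 | intermediate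
23 | 1-[(2S)-5,7-dihydroxy-2-(4-hydroxyphenyl)-3,4-dihydro-2H-chromen-8-yl]-2-(4-hydroxyphenyl)ethane-1,2-dione | O=C(C(=O)c1c(O)cc(O)c2c1O[C@H](c1ccc(O)cc1)CC2)c1ccc(O)cc1 | target

**Step count**
- Total step count: 9.
- Longest linear sequence: 6 (steps 1, 2, 3, 4, 8, 9).

**Steps most likely to fail**

1. **Step 8 (key step).**
   - Risks: proton transfer from the acidic ring C–H bonds to the benzylic carbanion before the epoxide is opened, attack at the benzylic instead of the terminal epoxide carbon, and lithiation at C6 in competition with C8.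
   - The fallback builds ring C stepwise by known chemistry. It sets out from 3 and comes back to the route at 18, and so at 22.
   - Claisen–Schmidt condensation of 3 with 1-[4-(methoxymethoxy)phenyl]ethan-1-one F1 (made from 4'-hydroxyacetophenone, MOMCl and i-Pr2NEt) should give (E)-3-[2-fluoro-4,6-bis(methoxymethoxy)phenyl]-1-[4-(methoxymethoxy)phenyl]prop-2-en-1-one F2.
   - Hydrogenation of the alkene (H2, Pd/C, EtOAc) should give the dihydrochalcone F3.
   - Asymmetric transfer hydrogenation with RuCl[(S,S)-TsDPEN](p-cymene) and HCO2H/Et3N should give the (S)-alcohol F4.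
   - KOt-Bu in DMSO should close ring C by intramolecular SNAr at the C–F carbon to give (2S)-5,7-bis(methoxymethoxy)-2-[4-(methoxymethoxy)phenyl]chromane F5.
   - NBS in CH2Cl2 at low temperature should brominate C8 to give the 8-bromoflavan F6.
   - Bromine–lithium exchange with n-BuLi gives 18, which is carried on with 13 and 20 as in step 8.

2. **Step 9.**
   - Risks: acid-induced ionisation of the C2–O1 bond through a para-oxybenzyl cation, with erosion of configurational purity or ring opening, and ketalisation at the diketone.
   - The fallback sets out from 22 and comes back at 23. It replaces Brønsted-acid hydrolysis by a buffered silyl transfer.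
   - TMSOTf and 2,2'-bipyridyl in MeCN should convert the four aryl MOM ethers under nearly neutral conditions into the tetrakis(trimethylsilyl) ether F8.
   - Water at room temperature then cleaves F8 to 23.

3. **Step 4.**
   - Risks: ionisation and self-alkylation of the very electron-rich benzylic sulfonate, and electron transfer from the stannyl anion leading to bibenzyl formation.
   - The fallback sets out from 4 and comes back at 6. It inverts the polarity of the tin–carbon bond formation.
   - An Appel reaction (PPh3, CCl4, CH2Cl2) should give 2-(chloromethyl)-1-fluoro-3,5-bis(methoxymethoxy)benzene F7.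
   - F7 is then stannylated under Barbier conditions (Mg, Bu3SnCl, THF, ultrasound), so that the benzylic magnesium species is captured by the tin electrophile as it forms.

**Further compounds**
F1 | step 8 | 1-[4-(methoxymethoxy)phenyl]ethan-1-one | CC(=O)c1ccc(OCOC)cc1
F2 | step 8 | (E)-3-[2-fluoro-4,6-bis(methoxymethoxy)phenyl]-1-[4-(methoxymethoxy)phenyl]prop-2-en-1-one | O=C(/C=C/c1c(OCOC)cc(OCOC)cc1F)c1ccc(OCOC)cc1
F3 | step 8 | 3-[2-fluoro-4,6-bis(methoxymethoxy)phenyl]-1-[4-(methoxymethoxy)phenyl]propan-1-one | O=C(CCc1c(OCOC)cc(OCOC)cc1F)c1ccc(OCOC)cc1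
F4 | step 8 | (1S)-3-[2-fluoro-4,6-bis(methoxymethoxy)phenyl]-1-[4-(methoxymethoxy)phenyl]propan-1-ol | O[C@H](c1ccc(OCOC)cc1)CCc1c(OCOC)cc(OCOC)cc1F
F5 | step 8 | (2S)-5,7-bis(methoxymethoxy)-2-[4-(methoxymethoxy)phenyl]chromane | c1c(OCOC)cc(OCOC)c2c1O[C@H](c1ccc(OCOC)cc1)CC2
F6 | step 8 | (2S)-8-bromo-5,7-bis(methoxymethoxy)-2-[4-(methoxymethoxy)phenyl]chromane | Brc1c(OCOC)cc(OCOC)c2c1O[C@H](c1ccc(OCOC)cc1)CC2
F7 | step 4 | 2-(chloromethyl)-1-fluoro-3,5-bis(methoxymethoxy)benzene | ClCc1c(OCOC)cc(OCOC)cc1F
F8 | step 9 | tetrakis(trimethylsilyl) ether of 23 | O=C(C(=O)c1c(O[Si](C)(C)C)cc(O[Si](C)(C)C)c2c1O[C@H](c1ccc(O[Si](C)(C)C)cc1)CC2)c1ccc(O[Si](C)(C)C)cc1
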